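**Retrosynthetic overview**
1. Target 18 ⇐ 17 (thirteen OMe, one OH) by global O-demethylation. The chain is read as A–O–B–O–C–O–D–O–E, with rings B and D pentaoxygenated.
2. Key disconnection (no metal-catalysed C–O coupling): each tri-ortho-substituted ether (A–O–B, C–O–D) ⇐ hindered 2,6-dimethoxyphenoxide + 5-bromo-2,3-dimethoxy-1,4-benzoquinone 3 by addition–elimination. The two quinone C=O groups become ring oxygens of B and D.
3. Each remaining ether (B–O–C, D–O–E) ⇐ the hindered OH of the reduced, mono-methylated quinone ring + 4-fluoro-2,6-dimethoxybenzaldehyde 8 (SNAr). Dakin oxidation of the CHO then gives the next hindered phenol.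
4. No ring is formed in the route. The rings come intact from 4 (ring A), 3 (rings B and D) and 8 (rings C and E) and are joined in the order A, B, C, D, E.

Assumption: the target is achiral (no stereocentre, no stable axis), so no configuration has to be set; 1, 4 and 8 are taken as catalogue compounds.

**Step 1**
Reactants: 1 2,3,4-trimethoxyphenol
Product: 2 6-bromo-2,3,4-trimethoxyphenol
Conditions: NBS (1.0 equiv), CH2Cl2, −20 to 0 °C
Reagents that add atoms: N-bromosuccinimide (O=C1CCC(=O)N1Br)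
Why: Electrophilic aromatic bromination of the electron-rich phenol ortho to OH (para is blocked); the regiochemistry is uncritical because either mono-bromide gives the same quinone 3.

**Step 2**
Reactants: 2 6-bromo-2,3,4-trimethoxyphenol
Product: 3 5-bromo-2,3-dimethoxy-1,4-benzoquinone
Conditions: PhI(OAc)2, MeCN/H2O, 0 °C
Reagents that add atoms: water (O)
Why: Hypervalent-iodine oxidative demethylation of a p-methoxyphenol, in which water adds at the para carbon and the hemiketal loses MeOH to give the p-quinone.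

**Step 3**
Reactants: 4 2,4,6-trimethoxyphenol; 3 5-bromo-2,3-dimethoxy-1,4-benzoquinone
Product: 5 2,3-dimethoxy-5-(2,4,6-trimethoxyphenoxy)-1,4-benzoquinone
Conditions: K2CO3 (1.0 equiv), DMF, 0 °C to rt, Ar
Reagents that add atoms: none
Why: Addition–elimination (nucleophilic vinylic substitution) of a phenoxide on a bromoquinone, the known route to aryloxyquinones; attack at C–Br or at the neighbouring C–H followed by loss of HBr gives the same product because the 2,3-dimethoxyquinone core is symmetric, and the high electrophilicity of the quinone lets the di-ortho-substituted phenoxide react at room temperature.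

**Step 4**
Reactants: 5 2,3-dimethoxy-5-(2,4,6-trimethoxyphenoxy)-1,4-benzoquinone
Product: 7 2,3,4-trimethoxy-6-(2,4,6-trimethoxyphenoxy)phenol, via hydroquinone 6 (not isolated)
Conditions: Na2S2O4, THF/H2O, rt; then MeI (1.0 equiv), K2CO3 (1.0 equiv), acetone, 0 °C to rt, Ar
Reagents that add atoms: iodomethane (CI)
Why: Dithionite reduction of the quinone followed by a sterically controlled Williamson mono-methylation, which takes the OH that has a free ortho position and leaves the OH flanked by OMe and the bulky aryloxy group.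

**Step 5**
Reactants: 7 2,3,4-trimethoxy-6-(2,4,6-trimethoxyphenoxy)phenol; 8 4-fluoro-2,6-dimethoxybenzaldehyde
Product: 9 2,6-dimethoxy-4-[2,3,4-trimethoxy-6-(2,4,6-trimethoxyphenoxy)phenoxy]benzaldehyde
Conditions: Cs2CO3, DMSO, 110 °C, Ar
Reagents that add atoms: none
Why: SNAr through a Meisenheimer complex at the fluorine para to the aldehyde; the electrophilic carbon has two ortho hydrogens, so the hindered phenoxide can reach it.

**Step 6**
Reactants: 9 2,6-dimethoxy-4-[2,3,4-trimethoxy-6-(2,4,6-trimethoxyphenoxy)phenoxy]benzaldehyde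
Product: 11 2,6-dimethoxy-4-[2,3,4-trimethoxy-6-(2,4,6-trimethoxyphenoxy)phenoxy]phenol, via aryl formate 10 (not isolated)
Conditions: 30% H2O2, cat. H2SO4, MeOH, rt
Reagents that add atoms: hydrogen peroxide (OO)
Why: Acid-catalysed Dakin oxidation, in which the electron-rich tri-oxygenated aryl group migrates to oxygen and the aryl formate is methanolysed in the same pot.

**Step 7**
Reactants: 11 2,6-dimethoxy-4-[2,3,4-trimethoxy-6-(2,4,6-trimethoxyphenoxy)phenoxy]phenol; 3 5-bromo-2,3-dimethoxy-1,4-benzoquinone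
Product: 12 2,3-dimethoxy-5-{2,6-dimethoxy-4-[2,3,4-trimethoxy-6-(2,4,6-trimethoxyphenoxy)phenoxy]phenoxy}-1,4-benzoquinone
Conditions: K2CO3 (1.0 equiv), DMF, 0 °C to rt, Ar
Reagents that add atoms: none
Why: Second addition–elimination of a hindered phenoxide on the bromoquinone, as in step 3, forming the C–O–D ether.

**Step 8**
Reactants: 12 2,3-dimethoxy-5-{2,6-dimethoxy-4-[2,3,4-trimethoxy-6-(2,4,6-trimethoxyphenoxy)phenoxy]phenoxy}-1,4-benzoquinone
Product: 14 2,3,4-trimethoxy-6-{2,6-dimethoxy-4-[2,3,4-trimethoxy-6-(2,4,6-trimethoxyphenoxy)phenoxy]phenoxy}phenol, via hydroquinone 13 (not isolated)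
Conditions: Na2S2O4, THF/H2O, rt; then MeI (1.0 equiv), K2CO3 (1.0 equiv), acetone, 0 °C to rt, Ar
Reagents that add atoms: iodomethane (CI)
Why: Dithionite reduction and sterically controlled Williamson mono-methylation at the less hindered OH, as in step 4.

**Step 9**
Reactants: 14 2,3,4-trimethoxy-6-{2,6-dimethoxy-4-[2,3,4-trimethoxy-6-(2,4,6-trimethoxyphenoxy)phenoxy]phenoxy}phenol; 8 4-fluoro-2,6-dimethoxybenzaldehyde
Product: 15 2,6-dimethoxy-4-(2,3,4-trimethoxy-6-{2,6-dimethoxy-4-[2,3,4-trimethoxy-6-(2,4,6-trimethoxyphenoxy)phenoxy]phenoxy}phenoxy)benzaldehyde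
Conditions: Cs2CO3, DMSO, 110 °C, Ar
Reagents that add atoms: none
Why: SNAr of the hindered phenoxide at the unhindered C–F carbon para to the aldehyde, as in step 5.

**Step 10**
Reactants: 15 2,6-dimethoxy-4-(2,3,4-trimethoxy-6-{2,6-dimethoxy-4-[2,3,4-trimethoxy-6-(2,4,6-trimethoxyphenoxy)phenoxy]phenoxy}phenoxy)benzaldehyde
Product: 17 2,6-dimethoxy-4-(2,3,4-trimethoxy-6-{2,6-dimethoxy-4-[2,3,4-trimethoxy-6-(2,4,6-trimethoxyphenoxy)phenoxy]phenoxy}phenoxy)phenol, via aryl formate 16 (not isolated)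
Conditions: 30% H2O2, cat. H2SO4, MeOH, rt
Reagents that add atoms: hydrogen peroxide (OO)
Why: Acid-catalysed Dakin oxidation with in-situ methanolysis of the formate, as in step 6.

**Step 11**
Reactants: 17 2,6-dimethoxy-4-(2,3,4-trimethoxy-6-{2,6-dimethoxy-4-[2,3,4-trimethoxy-6-(2,4,6-trimethoxyphenoxy)phenoxy]phenoxy}phenoxy)phenol
Product: 18 5-(2,3,4-trihydroxy-6-{2,6-dihydroxy-4-[2,3,4-trihydroxy-6-(2,4,6-trihydroxyphenoxy)phenoxy]phenoxy}phenoxy)benzene-1,2,3-triol
Conditions: BBr3 (excess), CH2Cl2, −78 °C to rt, Ar; then H2O, 0 °C; degassed work-up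
Reagents that add atoms: none
Why: Lewis-acid ether cleavage in which bromide removes each methyl group by SN2 attack on the BBr3-complexed methoxy group, while the diaryl ether bonds offer no sp3 carbon and survive.

**Compound list**
1 | 2,3,4-trimethoxyphenol | COc1ccc(O)c(OC)c1OC | starting material
2 | 6-bromo-2,3,4-trimethoxyphenol | COc1cc(Br)c(O)c(OC)c1OC | intermediate
3 | 5-bromo-2,3-dimethoxy-1,4-benzoquinone | COC1=C(OC)C(=O)C(Br)=CC1=O | intermediate
4 | 2,4,6-trimethoxyphenol (ring A) | COc1cc(OC)c(O)c(OC)c1 | starting material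
5 | 2,3-dimethoxy-5-(2,4,6-trimethoxyphenoxy)-1,4-benzoquinone | COC1=C(OC)C(=O)C(Oc2c(OC)cc(OC)cc2OC)=CC1=O | intermediate
6 | 2,3-dimethoxy-5-(2,4,6-trimethoxyphenoxy)benzene-1,4-diol | COc1c(OC)c(O)c(Oc2c(OC)cc(OC)cc2OC)cc1O | intermediate (not isolated)
7 | 2,3,4-trimethoxy-6-(2,4,6-trimethoxyphenoxy)phenol | COc1cc(Oc2c(OC)cc(OC)cc2OC)c(O)c(OC)c1OC | intermediate
8 | 4-fluoro-2,6-dimethoxybenzaldehyde | COc1cc(F)cc(OC)c1C=O | starting material
9 | 2,6-dimethoxy-4-[2,3,4-trimethoxy-6-(2,4,6-trimethoxyphenoxy)phenoxy]benzaldehyde | COc1cc(Oc2c(OC)c(OC)c(OC)cc2Oc2c(OC)cc(OC)cc2OC)cc(OC)c1C=O | intermediate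
10 | 2,6-dimethoxy-4-[2,3,4-trimethoxy-6-(2,4,6-trimethoxyphenoxy)phenoxy]phenyl formate | COc1cc(Oc2c(OC)c(OC)c(OC)cc2Oc2c(OC)cc(OC)cc2OC)cc(OC)c1OC=O | intermediate (not isolated)
11 | 2,6-dimethoxy-4-[2,3,4-trimethoxy-6-(2,4,6-trimethoxyphenoxy)phenoxy]phenol | COc1cc(Oc2c(OC)c(OC)c(OC)cc2Oc2c(OC)cc(OC)cc2OC)cc(OC)c1O | intermediate
12 | 2,3-dimethoxy-5-{2,6-dimethoxy-4-[2,3,4-trimethoxy-6-(2,4,6-trimethoxyphenoxy)phenoxy]phenoxy}-1,4-benzoquinone | COC1=C(OC)C(=O)C(Oc2c(OC)cc(Oc3c(OC)c(OC)c(OC)cc3Oc3c(OC)cc(OC)cc3OC)cc2OC)=CC1=O | intermediate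
13 | 2,3-dimethoxy-5-{2,6-dimethoxy-4-[2,3,4-trimethoxy-6-(2,4,6-trimethoxyphenoxy)phenoxy]phenoxy}benzene-1,4-diol | COc1c(OC)c(O)c(Oc2c(OC)cc(Oc3c(OC)c(OC)c(OC)cc3Oc3c(OC)cc(OC)cc3OC)cc2OC)cc1O | intermediate (not isolated)
14 | 2,3,4-trimethoxy-6-{2,6-dimethoxy-4-[2,3,4-trimethoxy-6-(2,4,6-trimethoxyphenoxy)phenoxy]phenoxy}phenol | COc1c(OC)c(O)c(Oc2c(OC)cc(Oc3c(OC)c(OC)c(OC)cc3Oc3c(OC)cc(OC)cc3OC)cc2OC)cc1OC | intermediate
15 | 2,6-dimethoxy-4-(2,3,4-trimethoxy-6-{2,6-dimethoxy-4-[2,3,4-trimethoxy-6-(2,4,6-trimethoxyphenoxy)phenoxy]phenoxy}phenoxy)benzaldehyde | COc1cc(Oc2c(OC)c(OC)c(OC)cc2Oc2c(OC)cc(Oc3c(OC)c(OC)c(OC)cc3Oc3c(OC)cc(OC)cc3OC)cc2OC)cc(OC)c1C=O | intermediate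
16 | 2,6-dimethoxy-4-(2,3,4-trimethoxy-6-{2,6-dimethoxy-4-[2,3,4-trimethoxy-6-(2,4,6-trimethoxyphenoxy)phenoxy]phenoxy}phenoxy)phenyl formate | COc1cc(Oc2c(OC)c(OC)c(OC)cc2Oc2c(OC)cc(Oc3c(OC)c(OC)c(OC)cc3Oc3c(OC)cc(OC)cc3OC)cc2OC)cc(OC)c1OC=O | intermediate (not isolated)
17 | 2,6-dimethoxy-4-(2,3,4-trimethoxy-6-{2,6-dimethoxy-4-[2,3,4-trimethoxy-6-(2,4,6-trimethoxyphenoxy)phenoxy]phenoxy}phenoxy)phenol | COc1cc(Oc2c(OC)c(OC)c(OC)cc2Oc2c(OC)cc(Oc3c(OC)c(OC)c(OC)cc3Oc3c(OC)cc(OC)cc3OC)cc2OC)cc(OC)c1O | intermediate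
18 | 5-(2,3,4-trihydroxy-6-{2,6-dihydroxy-4-[2,3,4-trihydroxy-6-(2,4,6-trihydroxyphenoxy)phenoxy]phenoxy}phenoxy)benzene-1,2,3-triol (CNP0273977.0, achiral) | Oc1cc(O)c(Oc2cc(O)c(O)c(O)c2Oc2cc(O)c(Oc3cc(O)c(O)c(O)c3Oc3cc(O)c(O)c(O)c3)c(O)c2)c(O)c1 | target

**Step count and risks**
Total step count: 11. Longest linear sequence: 11 steps (1 to 18 through 2, 3, 5, 7, 9, 11, 12, 14, 15 and 17).

Most likely to fail, first: step 4 (the same question recurs in step 8). The mono-methylation relies only on steric bias between the two hydroquinone OH groups; a poor ratio or over-methylation gives dead-end ethers. The fallback sets out from quinone 5 and builds the regiochemistry by acyl transfer, which is more sensitive to crowding than alkylation. Reductive acetylation (Zn dust, Ac2O, NaOAc, rt) gives 2,3-dimethoxy-5-(2,4,6-trimethoxyphenoxy)-1,4-phenylene diacetate F1. Pyrrolidine (1.05 equiv, THF, 0 °C) cleaves only the acetate with a free ortho position and gives 4-hydroxy-2,3-dimethoxy-6-(2,4,6-trimethoxyphenoxy)phenyl acetate F2. (Trimethylsilyl)diazomethane with i-Pr2NEt in MeOH/MeCN methylates the single free OH to 2,3,4-trimethoxy-6-(2,4,6-trimethoxyphenoxy)phenyl acetate F3. K2CO3 in MeOH then frees the hindered OH, and the route is rejoined at 7.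

Most likely to fail, second: step 7. The phenoxide of 11 is a strong reductant; electron transfer to quinone 3 can outrun C–O bond formation and can fragment the 4-aryloxy-2,6-dimethoxyphenol unit. The fallback sets out from 11 and uses bromophenol 2 from step 1 in a copper-catalysed Ullmann coupling that never passes through a quinone. Benzylation of 2 (BnBr, K2CO3, acetone) gives 2-(benzyloxy)-1-bromo-3,4,5-trimethoxybenzene F4. Coupling of F4 with 11 (CuI cat., N,N-dimethylglycine, Cs2CO3, dioxane, 110 °C) gives 2-(benzyloxy)-3,4,5-trimethoxy-1-{2,6-dimethoxy-4-[2,3,4-trimethoxy-6-(2,4,6-trimethoxyphenoxy)phenoxy]phenoxy}benzene F5. Hydrogenolysis (H2, Pd/C, EtOAc) returns to the route at 14, which also bypasses step 8.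

Most likely to fail, third: step 9. The most hindered phenoxide of the route must attack an only moderately activated fluoroarene at 110 °C, so slow conversion and thermal or oxidative loss of 14 are likely. The fallback sets out from 14 and uses a far more electrophilic partner at room temperature. 2,4,6-Trifluorobenzaldehyde (K2CO3, DMF, rt) is attacked at the para fluorine and gives 2,6-difluoro-4-(2,3,4-trimethoxy-6-{2,6-dimethoxy-4-[2,3,4-trimethoxy-6-(2,4,6-trimethoxyphenoxy)phenoxy]phenoxy}phenoxy)benzaldehyde F6. NaOMe in MeOH/THF at 60 °C exchanges both ortho fluorines for methoxy groups and returns to the route at 15.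

**Further compounds**
F1 | step 4 | 2,3-dimethoxy-5-(2,4,6-trimethoxyphenoxy)-1,4-phenylene diacetate | COc1c(OC)c(OC(C)=O)c(Oc2c(OC)cc(OC)cc2OC)cc1OC(C)=O
F2 | step 4 | 4-hydroxy-2,3-dimethoxy-6-(2,4,6-trimethoxyphenoxy)phenyl acetate | COc1c(OC)c(OC(C)=O)c(Oc2c(OC)cc(OC)cc2OC)cc1O
F3 | step 4 | 2,3,4-trimethoxy-6-(2,4,6-trimethoxyphenoxy)phenyl acetate | COc1c(OC)c(OC(C)=O)c(Oc2c(OC)cc(OC)cc2OC)cc1OC
F4 | step 7 | 2-(benzyloxy)-1-bromo-3,4,5-trimethoxybenzene | COc1cc(Br)c(OCc2ccccc2)c(OC)c1OC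
F5 | step 7 | 2-(benzyloxy)-3,4,5-trimethoxy-1-{2,6-dimethoxy-4-[2,3,4-trimethoxy-6-(2,4,6-trimethoxyphenoxy)phenoxy]phenoxy}benzene | COc1cc(Oc2c(OC)cc(Oc3c(OC)c(OC)c(OC)cc3Oc3c(OC)cc(OC)cc3OC)cc2OC)c(OCc2ccccc2)c(OC)c1OC
F6 | step 9 | 2,6-difluoro-4-(2,3,4-trimethoxy-6-{2,6-dimethoxy-4-[2,3,4-trimethoxy-6-(2,4,6-trimethoxyphenoxy)phenoxy]phenoxy}phenoxy)benzaldehyde | O=Cc1c(F)cc(Oc2c(OC)c(OC)c(OC)cc2Oc2c(OC)cc(Oc3c(OC)c(OC)c(OC)cc3Oc3c(OC)cc(OC)cc3OC)cc2OC)cc1F
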